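## Retrosynthetic overview

- Chondrillin 15 is read as the (3R,6S) isomer (dioxine numbering O1, O2, C3, C4=C5, C6; hexadecyl cis and methoxy trans to the acetate arm). It comes from acid 14, and 14 from invertive methanolysis at C6 of the bridged acylal 13. In 13 a temporary lactone bridge (ring B) runs from the C3 acetic arm to C6; it can only exist cis, so it ties the C6 configuration to C3.
- 13 comes from a one-flask formal [3+3] annulation that makes the C5–C6 bond (ketal carbon to ring CH=) and the O2–C3 bond of the dioxine (ring A). The partners are the silylperoxy orthoester 6 (C–O–O unit, from heptadecanenitrile) and the (S)-(Z)-stannylvinyl β-lactone 10 (three-carbon unit, from 3-(trimethylsilyl)propynal and acetyl chloride).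
- Enabling feature: C6 is a peroxyketal carbon bound to two oxygens (ring O1 and the methoxy O). At the orthoester level it ionises to an oxygen-stabilised carbenium ion that already carries the O1–O2 peroxide. The distal oxygen O2 can then reach C3 through a six-membered transition state across the cis C4=C5 alkene. C3 with its CH2–C(=O)O arm maps onto a β-lactone (ring C), whose C–O bond O2 displaces with inversion.
- Ring order: ring C (step 4) → ring A, then ring B, both in step 7 (ring C is consumed) → ring B opened in step 8, which sets C6.

Key step: step 7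

Assumption: O-trimethylsilylquinidine is taken to give the 4S lactone in step 4; if the sense of induction is the opposite, O-trimethylsilylquinine is used and nothing else changes.

## Route

Step 1
Reactants: 1 heptadecanenitrile
Product: 3 1,1,1-trimethoxyheptadecane, via methyl heptadecanimidate hydrochloride 2 (not isolated)
Conditions: HCl (g), MeOH (1.1 equiv), Et2O, 0 °C; then MeOH (excess), hexane, rt
Reagents that add atoms: methanol, CO
Why: Pinner reaction: HCl-promoted addition of methanol to the nitrile gives the imidate salt, whose methanolysis should give the orthoester with loss of ammonium chloride; no stereocenter is formed.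

Step 2
Reactants: 3 1,1,1-trimethoxyheptadecane
Product: 4 1,1-dimethoxyheptadec-1-ene
Conditions: TMSOTf (1.1 equiv), iPr2NEt (1.3 equiv), CH2Cl2, −78 °C → rt
Reagents that add atoms: none
Why: Silyl triflate/amine elimination of an orthoester (ionisation to the dimethoxycarbenium ion, then deprotonation of the α-CH2 by the hindered amine) is an established way to ketene acetals.

Step 3
Reactants: 4 1,1-dimethoxyheptadec-1-ene
Product: 6 triethyl[(1,1-dimethoxyheptadecyl)peroxy]silane, via 1-hydroperoxy-1,1-dimethoxyheptadecane 5 (not isolated)
Conditions: H2O2 (anhydrous, in Et2O, 5 equiv), −30 °C; then Et3SiCl, imidazole, CH2Cl2, 0 °C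
Reagents that add atoms: hydrogen peroxide, OO; chlorotriethylsilane, CC[Si](Cl)(CC)CC
Why: Markovnikov addition of a hydroperoxide O–H across an electron-rich O-substituted alkene (C-protonation to the dialkoxycarbenium ion, capture by the hydroperoxide) is the reaction type that gives peroxyketals from enol ethers; excess H2O2 should suppress the bis-adduct, and O-silylation of the hydroperoxide is routine.

Step 4
Reactants: 7 3-(trimethylsilyl)prop-2-ynal
Product: 8 (4S)-4-[(trimethylsilyl)ethynyl]oxetan-2-one
Conditions: AcCl, iPr2NEt, O-trimethylsilylquinidine (10 mol %), LiClO4, Et2O/CH2Cl2, −78 °C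
Reagents that add atoms: acetyl chloride, CC(=O)Cl
Why: Catalytic asymmetric ketene–aldehyde [2+2] cycloaddition (acyl halide–aldehyde cyclocondensation): ketene made in the flask is bound by the alkaloid as an ammonium enolate and adds to the LiClO4-activated ynal, and the alkaloid pseudoenantiomer sets the 4S center.

Step 5
Reactants: 8 (4S)-4-[(trimethylsilyl)ethynyl]oxetan-2-one
Product: 9 (4S)-4-ethynyloxetan-2-one
Conditions: TBAF (1.1 equiv), AcOH (1.2 equiv), THF, 0 °C
Reagents that add atoms: none
Why: Fluoride-induced protodesilylation of an alkynylsilane, buffered with acetic acid so that the β-lactone should not be opened; the stereocenter is not touched.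

Step 6
Reactants: 9 (4S)-4-ethynyloxetan-2-one
Product: 10 (4S)-4-[(Z)-2-(tributylstannyl)ethenyl]oxetan-2-one
Conditions: Bu3SnH, ZrCl4 (20 mol %), toluene, 0 °C
Reagents that add atoms: tributyltin hydride, CCCC[SnH](CCCC)CCCC
Why: Lewis-acid-catalysed trans-hydrostannation of a terminal alkyne (anti addition of Sn–H, tin at the terminal carbon) should give the (Z)-vinylstannane; the stereocenter is not touched.

Step 7
Reactants: 6 triethyl[(1,1-dimethoxyheptadecyl)peroxy]silane (1.3 equiv) + 10 (4S)-4-[(Z)-2-(tributylstannyl)ethenyl]oxetan-2-one
Product: 13 (1R,5R)-1-hexadecyl-2,6,7-trioxabicyclo[3.2.2]non-8-en-3-one, via acyclic silylperoxy ketal 11 (not isolated), via monocyclic dioxine silyl ester 12 (not isolated)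
Conditions: TMSOTf (1.5 equiv), 4 Å MS, CH2Cl2, −78 → −20 °C; KF (aq) work-up
Reagents that add atoms: none
Why: Proposed new method: TMSOTf should remove one methoxide from 6 to give a methoxy(silylperoxy)carbenium ion, which is attacked at the tin-bearing carbon of the (Z)-vinylstannane 10 (ipso-destannylation with retention of alkene geometry, C5–C6 bond, giving 11), after which the silylperoxy oxygen opens the silyl-activated β-lactone at its allylic carbon (6-exo-tet SN2, O2–C3 bond, dioxine ring, giving 12); this is a formal [3+3] annulation. The closest known reaction types are the [3+2] annulation of silylperoxy carbenium ions with alkenes (C–C then C–O bond formation with loss of the silyl group), Lewis-acid substitution of peroxyketals by allylstannanes, electrophilic ipso substitution of vinylstannanes and alkyl–oxygen opening of β-lactones by heteroatom nucleophiles. C3 is set by inversion at the 4S lactone carbon of 10, which gives 3R. In the same flask the remaining methoxy group of 12 should ionise and the silyl ester close onto C6 (seven-membered lactone ring, transannular capture of the cyclic peroxycarbenium ion); the bridge can only form cis to the C3 arm, so both C6 epimers of 12 should converge on the single acylal 13, driven by exchange of a silyl ester for a silyl methyl ether. The step needs loss of methoxide and not of the silylperoxide (the methoxy oxygen is the more basic site, as in Lewis-acid ionisation of peroxyketals), ipso and not β attack on the alkene (β-tin stabilisation of the cation), and SN2 and not SN1 opening of the allylic lactone (low temperature, nucleophile held in reach by the Z alkene).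

Step 8
Reactants: 13 (1R,5R)-1-hexadecyl-2,6,7-trioxabicyclo[3.2.2]non-8-en-3-one
Product: 14 2-[(3R,6S)-6-hexadecyl-6-methoxy-3,6-dihydro-1,2-dioxin-3-yl]acetic acid
Conditions: MeOH/CH2Cl2 (1:1), PPTS (5 mol %), −30 → 0 °C
Reagents that add atoms: methanol, CO
Why: Acid-catalysed alcoholysis of a strained bridged acylal (alkyl–oxygen cleavage assisted by ring oxygen O1): the carboxyl group can only leave from the face it bridges, cis to the C3 arm, and methanol should add to the nascent cyclic peroxycarbenium ion from the opposite face along the axial trajectory before the ring relaxes, so C6 is inverted and the methoxy group ends trans to the acetic acid arm (6S), while the cold buffered medium should leave the less strained product ketal un-ionised.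

Step 9
Reactants: 14 2-[(3R,6S)-6-hexadecyl-6-methoxy-3,6-dihydro-1,2-dioxin-3-yl]acetic acid
Product: 15 chondrillin (methyl 2-[(3R,6S)-6-hexadecyl-6-methoxy-3,6-dihydro-1,2-dioxin-3-yl]acetate)
Conditions: TMSCHN2, MeOH/toluene, 0 °C
Reagents that add atoms: (trimethylsilyl)diazomethane, C[Si](C)(C)C=[N+]=[N-]
Why: Diazoalkane esterification of the carboxylic acid under neutral conditions, which should leave the peroxide, the ketal and both stereocenters untouched.

## Compound list

1 | heptadecanenitrile | CCCCCCCCCCCCCCCCC#N | starting material
2 | methyl heptadecanimidate hydrochloride (formed in the flask) | CCCCCCCCCCCCCCCCC(=[NH2+])OC.[Cl-] | intermediate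
3 | 1,1,1-trimethoxyheptadecane (trimethyl orthoheptadecanoate) | CCCCCCCCCCCCCCCCC(OC)(OC)OC | intermediate
4 | 1,1-dimethoxyheptadec-1-ene | CCCCCCCCCCCCCCCC=C(OC)OC | intermediate
5 | 1-hydroperoxy-1,1-dimethoxyheptadecane (formed in the flask) | CCCCCCCCCCCCCCCCC(OC)(OC)OO | intermediate
6 | triethyl[(1,1-dimethoxyheptadecyl)peroxy]silane | CCCCCCCCCCCCCCCCC(OC)(OC)OO[Si](CC)(CC)CC | intermediate
7 | 3-(trimethylsilyl)prop-2-ynal | C[Si](C)(C)C#CC=O | starting material
8 | (4S)-4-[(trimethylsilyl)ethynyl]oxetan-2-one | O=C1C[C@H](O1)C#C[Si](C)(C)C | intermediate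
9 | (4S)-4-ethynyloxetan-2-one | O=C1C[C@H](O1)C#C | intermediate
10 | (4S)-4-[(Z)-2-(tributylstannyl)ethenyl]oxetan-2-one | O=C1C[C@H](O1)/C=C\[Sn](CCCC)(CCCC)CCCC | intermediate
11 | (4S)-4-[(1Z)-3-methoxy-3-[(triethylsilyl)peroxy]nonadec-1-en-1-yl]oxetan-2-one, both epimers at the ketal carbon (formed in the flask) | CCCCCCCCCCCCCCCCC(OC)(OO[Si](CC)(CC)CC)/C=C\[C@@H]1CC(=O)O1 | intermediate
12 | trimethylsilyl 2-[(3R)-6-hexadecyl-6-methoxy-3,6-dihydro-1,2-dioxin-3-yl]acetate, both C6 epimers (formed in the flask) | CCCCCCCCCCCCCCCCC1(OC)C=C[C@@H](CC(=O)O[Si](C)(C)C)OO1 | intermediate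
13 | (1R,5R)-1-hexadecyl-2,6,7-trioxabicyclo[3.2.2]non-8-en-3-one | CCCCCCCCCCCCCCCC[C@@]12OC(=O)C[C@@H](OO1)C=C2 | intermediate
14 | 2-[(3R,6S)-6-hexadecyl-6-methoxy-3,6-dihydro-1,2-dioxin-3-yl]acetic acid | CCCCCCCCCCCCCCCC[C@@]1(OC)C=C[C@@H](CC(=O)O)OO1 | intermediate
15 | chondrillin, methyl 2-[(3R,6S)-6-hexadecyl-6-methoxy-3,6-dihydro-1,2-dioxin-3-yl]acetate | CCCCCCCCCCCCCCCC[C@@]1(OC)C=C[C@@H](CC(=O)OC)OO1 | target

## Step count and risks

Total step count: 9. Longest linear sequence: 6 steps (steps 1, 2, 3, 7, 8, 9, or equally steps 4, 5, 6, 7, 8, 9).

Steps most likely to fail: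

Step 7 (Proposed new method). What may go wrong: ionisation at the silylperoxy oxygen with loss of the peroxide unit; protodestannylation or sluggish ipso attack; SN1 opening of the allylic lactone with erosion of the C3 configuration; or capture of the ring cation by the carboxyl group at C4 in place of C6. The fallback uses known reaction types and makes the two bonds one after the other. It sets out from 10. Stille acylation of 10 with heptadecanoyl chloride (Pd2(dba)3, tri(2-furyl)phosphine, THF) should give (4S)-4-[(1Z)-3-oxononadec-1-en-1-yl]oxetan-2-one F1 with retention of the Z geometry. Ethereal H2O2 with a trace of acid then adds to the ketone, and the hydroperoxy group opens the β-lactone at its ring CH carbon by alkyl–oxygen cleavage with inversion. This gives the dioxinol 2-[(3R)-6-hexadecyl-6-hydroxy-3,6-dihydro-1,2-dioxin-3-yl]acetic acid F2 as a ring–chain mixture of hemiketals. Carbodiimide lactonisation (EDC, CH2Cl2) traps the cis hemiketal, and the route is rejoined at 13.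

Step 8. What may go wrong: loss of facial selectivity through a relaxed, free peroxycarbenium ion; re-ionisation of the product ketal (epimerisation at C6); or acyl–oxygen cleavage of the lactone. The fallback sets out from 13. Ketal exchange under thermodynamic control (PPTS, MeOH, rt) gives 14 together with its C6 epimer 2-[(3R,6R)-6-hexadecyl-6-methoxy-3,6-dihydro-1,2-dioxin-3-yl]acetic acid F3. The two are separated by chromatography and F3 is returned to the same equilibration until it is consumed, so the route is rejoined at 14.

Step 6. What may go wrong: Lewis-acid opening of the propargylic β-lactone, or incomplete anti selectivity of the hydrostannation. The fallback sets out from 9. Stannylation of the alkyne C–H with Bu3SnOMe gives (4S)-4-[(tributylstannyl)ethynyl]oxetan-2-one F4. Hydrozirconation with Cp2Zr(H)Cl followed by protonolysis (syn addition, cis reduction of the stannylalkyne) then gives the Z-vinylstannane, and the route is rejoined at 10.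

Further compounds
F1 | step 7 | (4S)-4-[(1Z)-3-oxononadec-1-en-1-yl]oxetan-2-one | CCCCCCCCCCCCCCCCC(=O)/C=C\[C@@H]1CC(=O)O1
F2 | step 7 | 2-[(3R)-6-hexadecyl-6-hydroxy-3,6-dihydro-1,2-dioxin-3-yl]acetic acid (hemiketal epimers) | CCCCCCCCCCCCCCCCC1(O)C=C[C@@H](CC(=O)O)OO1
F3 | step 8 | 2-[(3R,6R)-6-hexadecyl-6-methoxy-3,6-dihydro-1,2-dioxin-3-yl]acetic acid | CCCCCCCCCCCCCCCC[C@]1(OC)C=C[C@@H](CC(=O)O)OO1
F4 | step 6 | (4S)-4-[(tributylstannyl)ethynyl]oxetan-2-one | O=C1C[C@H](O1)C#C[Sn](CCCC)(CCCC)CCCC
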